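**Retrosynthetic overview**
- Enabling feature: the pyran ring O2–C1H2–C8a=C4a–C4H=C3 is a benzo-fused 2H-pyran. It is the closed valence isomer of the 1-oxatriene O=C3–C4H=C4a–C8a=C1H2 (an o-quinodimethane), which is the open form of a 7-acylbenzocyclobutene (C4 = ring C7, C1 = ring C8).
- Read this way, the enol-ether carbon C3 is a latent ketone. C3 and the aroyl carbon are then the two carbonyl carbons of an unsymmetrical 1,2-diketone, and its central C(=O)–C(=O) bond is the convergent disconnection: aroylstannane (unmasked acyl anion) plus benzocyclobutene acid chloride.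
- Ring order: both benzene rings and the cyclobutene are bought. The pyran ring is the only ring made, in the coupling flask, by 4π opening of the cyclobutene and oxa-6π closure, driven by strain release and rearomatisation.
- Fragments: 2,4-dimethoxybenzaldehyde to the aroylstannane (1 step); 4,5-dimethoxy-1-cyanobenzocyclobutene to the acid and then the acid chloride (2 steps).

Key step: step 4

Assumption: the target has no stereocentre and its only non-aromatic C=C bond is endocyclic, so it is achiral and there is no enantiomer to select. The benzocyclobutene building block is therefore used as the racemate.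

**Step 1**
Reactants: 1 2,4-dimethoxybenzaldehyde
Product: 3 tributyl(2,4-dimethoxybenzoyl)stannane, via lithium (2,4-dimethoxyphenyl)(tributylstannyl)methanolate 2 (not isolated)
Conditions: Bu3SnH, LDA, THF, 0 °C; add 1, −78 °C; then 1,1'-(azodicarbonyl)dipiperidine (ADD), −78 → 0 °C; H2O quench; argon, exclusion of light
Reagents that add atoms: tributyltin hydride, CCCC[SnH](CCCC)CCCC (lithiated in the flask to Bu3SnLi, [Li][Sn](CCCC)(CCCC)CCCC)
Why: Stannyl-anion 1,2-addition to the aldehyde followed by in-flask hydride-transfer (Oppenauer-type) oxidation of the lithium alkoxide by the azodicarboxamide is the standard entry to acylstannanes, spares the aryl methyl ethers, and erases the racemic carbinol centre of 2 at once.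

**Step 2**
Reactants: 4 rac-3,4-dimethoxybicyclo[4.2.0]octa-1,3,5-triene-7-carbonitrile (4,5-dimethoxy-1-cyanobenzocyclobutene)
Product: 5 rac-3,4-dimethoxybicyclo[4.2.0]octa-1,3,5-triene-7-carboxylic acid
Conditions: KOH, EtOH/H2O, reflux; then aq. HCl, 0 °C
Reagents that add atoms: potassium hydroxide, [K+].[OH-]; water, O
Why: Alkaline nitrile hydrolysis runs far below the temperature at which the benzocyclobutene opens, and the C7 centre may stay racemic because step 4 destroys it.

**Step 3**
Reactants: 5 rac-3,4-dimethoxybicyclo[4.2.0]octa-1,3,5-triene-7-carboxylic acid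
Product: 6 rac-3,4-dimethoxybicyclo[4.2.0]octa-1,3,5-triene-7-carbonyl chloride
Conditions: (COCl)2, DMF (cat.), CH2Cl2, 0 °C → rt; volatiles removed thoroughly, used crude
Reagents that add atoms: oxalyl chloride, O=C(Cl)C(=O)Cl
Why: Vilsmeier-type activation with oxalyl chloride and catalytic DMF forms the acid chloride without base and without heating, so neither ketene formation nor ring opening should intervene.

**Step 4**
Reactants: 3 tributyl(2,4-dimethoxybenzoyl)stannane; 6 rac-3,4-dimethoxybicyclo[4.2.0]octa-1,3,5-triene-7-carbonyl chloride
Product: 9 (6,7-dimethoxy-1H-isochromen-3-yl)(2,4-dimethoxyphenyl)methanone, via rac-1-(3,4-dimethoxybicyclo[4.2.0]octa-1,3,5-trien-7-yl)-2-(2,4-dimethoxyphenyl)ethane-1,2-dione 7 (not isolated), via (3Z)-3-(3,4-dimethoxy-6-methylidenecyclohexa-2,4-dien-1-ylidene)-1-(2,4-dimethoxyphenyl)propane-1,2-dione 8 (not isolated)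
Conditions: Pd2(dba)3 (2.5 mol %), P(2-furyl)3 (10 mol %), CO (1 atm), o-xylene (0.02 M), 70 °C; then 140 °C in the same flask
Reagents that add atoms: none
Why: Oxidative addition of acid chloride 6 to Pd(0), transfer of the intact aroyl group from tin (Stille-type transmetalation) and reductive elimination from the bis(acyl)palladium(II) species should forge the C(=O)–C(=O) bond of diketone 7, with the CO atmosphere holding back decarbonylation of either acyl ligand. Once the temperature is raised, the strained C7–C8 σ-bond of 7 opens in a conrotatory 4π process to the o-quinodimethane 8, whose proximal ketone oxygen then attacks the exocyclic CH2 in a disrotatory oxa-6π electrocyclisation that closes the pyran ring (O2–C1 bond) and restores the benzene ring. The closest known reaction types are the palladium-catalysed coupling of acylstannanes with acid chlorides to unsymmetrical 1,2-diketones and the thermal rearrangement of 1-acylbenzocyclobutenes to 3-substituted 1H-isochromenes. No stereocentre is created, the racemic one at C7 is erased, and the C3=C4 geometry is dictated by the six-membered ring. The step needs inward rotation of the ketoacyl group: a π-acceptor carbonyl substituent favours this mode, and because ring opening is reversible the outward isomer returns through 7 while the (Z)-isomer 8 is drained irreversibly by aromatisation, high dilution keeping bimolecular capture of 8 down. Site selectivity between the two carbonyl groups is secured by connectivity, since only the carbonyl carbon bonded to C7 lies within the 1-oxatriene, and cross- over homo-coupling is secured by the fixed electrophile (6) and nucleophile (3) roles.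

**Compound list**
1 | 2,4-dimethoxybenzaldehyde | COc1ccc(C=O)c(OC)c1 | starting material
2 | lithium (2,4-dimethoxyphenyl)(tributylstannyl)methanolate (racemic) | COc1ccc(C([O-])[Sn](CCCC)(CCCC)CCCC)c(OC)c1.[Li+] | intermediate
3 | tributyl(2,4-dimethoxybenzoyl)stannane | COc1ccc(C(=O)[Sn](CCCC)(CCCC)CCCC)c(OC)c1 | intermediate
4 | rac-3,4-dimethoxybicyclo[4.2.0]octa-1,3,5-triene-7-carbonitrile | N#CC1Cc2cc(OC)c(OC)cc21 | starting material
5 | rac-3,4-dimethoxybicyclo[4.2.0]octa-1,3,5-triene-7-carboxylic acid | O=C(O)C1Cc2cc(OC)c(OC)cc21 | intermediate
6 | rac-3,4-dimethoxybicyclo[4.2.0]octa-1,3,5-triene-7-carbonyl chloride | O=C(Cl)C1Cc2cc(OC)c(OC)cc21 | intermediate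
7 | rac-1-(3,4-dimethoxybicyclo[4.2.0]octa-1,3,5-trien-7-yl)-2-(2,4-dimethoxyphenyl)ethane-1,2-dione | COc1ccc(C(=O)C(=O)C2Cc3cc(OC)c(OC)cc32)c(OC)c1 | intermediate
8 | (3Z)-3-(3,4-dimethoxy-6-methylidenecyclohexa-2,4-dien-1-ylidene)-1-(2,4-dimethoxyphenyl)propane-1,2-dione | C=C1C=C(OC)C(OC)=C/C1=C/C(=O)C(=O)c1ccc(OC)cc1OC | intermediate
9 | (6,7-dimethoxy-1H-isochromen-3-yl)(2,4-dimethoxyphenyl)methanone (achiral) | COc1ccc(C(=O)C2=Cc3cc(OC)c(OC)cc3CO2)c(OC)c1 | target

**Step count**
- Total steps: 4.
- Longest linear sequence: 3 (steps 2, 3, 4).

**Steps most likely to fail**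

1. **Step 4.**
   - What may go wrong: loss of CO from the acylpalladium intermediates or sluggish acyl transfer from tin, so that C–C bond formation is outrun. In the thermal phase, bimolecular capture of the o-quinodimethane may compete with ring closure.
   - Fallback: a metal-free, staged union with a masked aroyl anion. It sets out from 1 and 6 and comes back to the route at 7.
   - Aldehyde 1 would be condensed with benzotriazole and ethanol/triethyl orthoformate under acid catalysis to give 1-[(2,4-dimethoxyphenyl)(ethoxy)methyl]-1H-benzotriazole F1.
   - Acid chloride 6 would be converted with MeNHOMe·HCl and pyridine into rac-N-methoxy-N-methyl-3,4-dimethoxybicyclo[4.2.0]octa-1,3,5-triene-7-carboxamide F2.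
   - Lithiation of F1 (n-BuLi, THF, −78 °C) and acylation by F2 would give the masked diketone 2-(benzotriazol-1-yl)-1-(3,4-dimethoxybicyclo[4.2.0]octa-1,3,5-trien-7-yl)-2-(2,4-dimethoxyphenyl)-2-ethoxyethan-1-one F3.
   - Dilute aqueous acid would release 7, which would be isolated and then heated on its own in dilute o-xylene to pass through 8 to 9.

2. **Step 1.**
   - What may go wrong: autoxidation and protodestannylation of the acylstannane during oxidation, work-up and purification, or incomplete hydride transfer from the alkoxide to the azo compound.
   - Fallback: stannylation at the acyl oxidation level instead of addition and oxidation. It sets out from 1 and comes back at 3.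
   - Pinnick oxidation of 1 would give 2,4-dimethoxybenzoic acid F4.
   - Oxalyl chloride with catalytic DMF would give 2,4-dimethoxybenzoyl chloride F5.
   - Palladium-catalysed stannylation of F5 with hexabutyldistannane would deliver 3, which could be taken into step 4 without chromatography.

3. **Step 3.**
   - What may go wrong: hydrolysis of the acid chloride on handling, and carry-over of hydrogen chloride that would protodestannylate 3 in the next step.
   - Fallback: a bench-stable acyl donor and a different coupling manifold. It sets out from 5 and comes back at 7, formed in the flask and carried on to 9 as in step 4.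
   - DCC/DMAP coupling of 5 with 4-methylbenzenethiol would give S-(4-methylphenyl) rac-3,4-dimethoxybicyclo[4.2.0]octa-1,3,5-triene-7-carbothioate F6, which can be purified.
   - F6 would be joined to 3 under neutral Liebeskind–Srogl-type conditions (Pd(0), copper(I) diphenylphosphinate), followed by the same temperature ramp.

**Further compounds**
F1 | step 4 | 1-[(2,4-dimethoxyphenyl)(ethoxy)methyl]-1H-benzotriazole (racemic) | CCOC(c1ccc(OC)cc1OC)n1nnc2ccccc21
F2 | step 4 | rac-N-methoxy-N-methyl-3,4-dimethoxybicyclo[4.2.0]octa-1,3,5-triene-7-carboxamide | CON(C)C(=O)C1Cc2cc(OC)c(OC)cc21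
F3 | step 4 | 2-(benzotriazol-1-yl)-1-(3,4-dimethoxybicyclo[4.2.0]octa-1,3,5-trien-7-yl)-2-(2,4-dimethoxyphenyl)-2-ethoxyethan-1-one (mixture of racemic diastereomers) | CCOC(C(=O)C1Cc2cc(OC)c(OC)cc21)(c1ccc(OC)cc1OC)n1nnc2ccccc21
F4 | step 1 | 2,4-dimethoxybenzoic acid | COc1ccc(C(=O)O)c(OC)c1
F5 | step 1 | 2,4-dimethoxybenzoyl chloride | COc1ccc(C(=O)Cl)c(OC)c1
F6 | step 3 | S-(4-methylphenyl) rac-3,4-dimethoxybicyclo[4.2.0]octa-1,3,5-triene-7-carbothioate | Cc1ccc(SC(=O)C2Cc3cc(OC)c(OC)cc32)cc1
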